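The green run held 64.8 % target and the blue run 92.9 %, and they differed in partner, 1.2 equiv against 3.6 equiv.

| setting | green | blue | gamma | delta |
|---|---|---|---|---|
| starting material | 25 mM | 25 mM | 25 mM | 25 mM |
| partner | 1.2 equiv | 3.6 equiv | 3.00 equiv | 1.00 equiv |
| second substrate | 2 equiv (in portions, 4) | 2 equiv (in portions, 4) | 2.00 equiv | 2.00 equiv (in portions, 4) |
| protic impurity | 5 mM | 5 mM | 5.00 mM | 5.00 mM |
| remark | run made earlier; portions every 2.5 s | run made earlier; portions every 2.5 s | everything together at the start | the portions of second substrate follow each other after 2.5 s, the first at the start |
| time |  |  | 15 min | 15 min |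

| run | time / min | target / % | starting material / % |
|---|---|---|---|
| green | 0.667 | 64.4 | 0 |
| green | 1.00 | 65.2 | 0 |
| green | 2.00 | 64.5 | 0 |
| green | 4.00 | 64.2 | 0.3 |
| green | 8.00 | 65.6 | 0.4 |
| blue | 0.667 | 92.9 | 0 |
| blue | 2.00 | 93.4 | 0 |
| blue | 4.00 | 92.7 | 0 |
| blue | 5.00 | 92.3 | 0 |
| blue | 8.00 | 93.2 | 0 |

(readings scatter by 0.5 percentage points)

- the winner by amount of target, in percent of the starting material charged; "neither" if no more than 2 percentage points parts them (gamma / delta / neither)
- how much target is there at the end, in percent of the starting material charged: gamma
- how much target is there at the end, in percent of the starting material charged: delta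

In both runs the starting material read zero at 0.667 min, and the target then stayed flat within the scatter of 0.5 percentage points, so I reckoned with final shares and not with rates.

From green I kept 3.07: this is the selectivity factor, the odds of target (target over the rest of the charged starting material) divided by the charged ratio of partner to second substrate. But blue gave 7.27, more than green, so the factor was not constant between the dosed runs.

No run showed a flask charged all at once, so I took the lower green value for both new flasks. Multiplied by the charged ratio and turned back into a share, it gave me 60.5 % for delta and 82.1 % for gamma.

The forecast gave 80 % for gamma, 57 % for delta and gamma as the winner, with the outcome “decided in the first seconds by a kinetic competition and not by time”. My figures differed from it, gamma higher and delta higher, but they named the same winner.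

The flasks gave 76.3 % for gamma and 57.8 % for delta, so gamma won, as the forecast said.

starting material + partner → target (k = 8.20 M⁻¹ s⁻¹); second substrate + partner → second product (k = 1.50 M⁻¹ s⁻¹); starting material + second substrate → cross product (k = 3.70 M⁻¹ s⁻¹); partner + protic impurity → quenched reagent (k = 0.880 M⁻¹ s⁻¹); 2 second substrate → homo dimer (k = 0.110 M⁻¹ s⁻¹) Gamma's own factor came to 2.15, less than green's, and gamma held 23.7 % cross product at the end. I carried that factor to a neighbouring flask, like gamma but charged with 7.50 equiv of partner, and its charged ratio gave 89.0 % target. That neighbour held 90.1 % target beside 9.93 % cross product.

(All runs are calculated with made-up constants, and the scatter is random.)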